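The target is the C2-symmetric syn head-to-tail cyclobutane dimer of seselin. The route rests on the aryl–O–CMe2 linkage of each 2,2-dimethyl-2H-pyran ring: arene C7–O and CMe2–CH= are cut, so that the acetone-type carbon returns to C7 as a cumyl-type silyl peroxide next to a C8 vinylsilane. In one operation a Hock 1,2-aryl shift from carbon to oxygen makes an aryloxycarbenium ion that the vinylsilane closes to the chromene, in both halves related by the C2 axis. The precursor is a bis(silyl peroxide) bis(vinylsilane) on the cyclobutane core, itself made by enantioselective [2+2] photodimerization of daphnetin bis(triflate).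

Key step: step 6

Remarks on the chemistry:
- Locants follow coumarin numbering in each half of the dimers (C2 lactone carbonyl, C3 and C4 cyclobutane carbons, C7 and C8 on the arene), with primes for the second half.
- Step 2 is written for the enantiomer of the chiral Lewis acid that leaves the C3-Re/C4-Si face of bound 3 open, which leads to the (3S,4R,3'S,4'R) dimer.
- From step 3 onward all conditions are anhydrous and free of base, because opening of the lactones would pass through an achiral all-cis diacid and erase the configuration.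

Step 1
Reactants: 1 daphnetin (7,8-dihydroxycoumarin)
Product: 3 7,8-bis(trifluoromethanesulfonyloxy)coumarin, via 7-monotriflate 2 (not isolated)
Conditions: Tf2O, pyridine, CH2Cl2, 0 °C to rt
Reagents that add atoms: trifluoromethanesulfonic anhydride, O=S(=O)(OS(=O)(=O)C(F)(F)F)C(F)(F)F
Why: O-sulfonylation of both phenols (aryl triflate formation), the more acidic 7-OH reacting first; no stereocentre is involved.

Step 2
Reactants: 3 7,8-bis(trifluoromethanesulfonyloxy)coumarin (two molecules)
Product: 4 (3S,4R,3'S,4'R) syn head-to-tail cyclobutane dimer tetra-triflate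
Conditions: hν (366 nm), AlBr3-activated B-(2,4,6-trifluorophenyl)oxazaborolidine from α,α-diphenylprolinol (50 mol%, enantiomer chosen for the configuration of 4), CH2Cl2, −75 °C
Reagents that add atoms: none
Why: Proposed new method: the chiral Lewis acid binds the lactone carbonyl of 3, shifts its absorption so that only the complex is excited at 366 nm, and covers one face of the C3=C4 bond, so that a second molecule of 3 should add head-to-tail to the open face from the same side (syn), which sets all four stereocentres at once; the closest known reaction types are the Lewis-acid-promoted [2+2] photodimerization of coumarin, which favours the syn head-to-tail dimer, and oxazaborolidine–AlBr3-catalysed enantioselective [2+2] photocycloadditions of coumarins.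

Step 3
Reactants: 4 dimer tetra-triflate; 5 tributyl(isopropenyl)stannane
Product: 7 (3S,4R,3'S,4'R)-7,7'-diisopropenyl-8,8'-bis(triflate) dimer, via mono-isopropenyl tris-triflate 6 (not isolated)
Conditions: Pd(PPh3)4 (10 mol%), LiCl, 1,4-dioxane, 80 °C
Reagents that add atoms: tributyl(isopropenyl)stannane (5), CCCC[Sn](CCCC)(CCCC)C(C)=C
Why: Stille coupling in which zerovalent palladium should insert into the two C7–OTf bonds, which have one ortho substituent, in preference to the C8–OTf bonds flanked by two, the electronic difference between the sites being small; the cyclobutane centres are not touched.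

Step 4
Reactants: 7 diisopropenyl bis(triflate) dimer; 8 (E)-tributyl[2-(trimethylsilyl)ethenyl]stannane
Product: 10 (3S,4R,3'S,4'R)-7,7'-diisopropenyl-8,8'-bis[(E)-2-(trimethylsilyl)ethenyl] dimer, via mono-silylvinyl triflate 9 (not isolated)
Conditions: Pd(PPh3)4 (10 mol%), CuI (monovalent copper iodide, 20 mol%), LiCl, DMF, 90 °C
Reagents that add atoms: (E)-tributyl[2-(trimethylsilyl)ethenyl]stannane (8), CCCC[Sn](CCCC)(CCCC)/C=C/[Si](C)(C)C
Why: Stille coupling with copper co-catalysis at the remaining, more hindered C8 triflates; the alkenyl group is transferred from tin with retention of the E geometry and the C–Si bond is inert.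

Step 5
Reactants: 10 diisopropenyl bis(silylvinyl) dimer
Product: 12 (3S,4R,3'S,4'R)-7,7'-bis[2-(triethylsilylperoxy)propan-2-yl]-8,8'-bis[(E)-2-(trimethylsilyl)ethenyl] dimer, via mono-peroxide 11 (not isolated)
Conditions: Co(thd)2 (thd = 2,2,6,6-tetramethylheptane-3,5-dionate, 20 mol%), O2 (1 atm), Et3SiH, ClCH2CH2Cl, rt
Reagents that add atoms: dioxygen, O=O; triethylsilane, CC[SiH](CC)CC
Why: Mukaiyama–Isayama silylperoxidation, in which a cobalt hydride transfers a hydrogen atom to the unhindered CH2 terminus of each isopropenyl group and the tertiary benzylic radical is trapped by O2 and silylated, whereas the 1,2-disubstituted silylvinyl groups, screened by Me3Si on one carbon and by the di-ortho-substituted, twisted arene on the other, should accept hydrogen far more slowly.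

Step 6
Reactants: 12 bis(silyl peroxide) bis(vinylsilane) dimer
Product: 16 target syn head-to-tail seselin dimer, via first aryloxycarbenium triflate 13 (not isolated), via half-annulated silyl peroxide 14 (not isolated), via second aryloxycarbenium triflate 15 (not isolated)
Conditions: TMSOTf (20 mol%), 2,6-di-tert-butyl-4-methylpyridine (10 mol%), 4 Å MS, CH2Cl2, −78 to −20 °C
Reagents that add atoms: none
Why: Proposed new method: Me3Si+ from TMSOTf silylates the outer peroxide oxygen and triggers a Hock (Criegee-type) heterolysis of the O–O bond with 1,2-shift of the arene from the quaternary carbon to the inner oxygen, which forms the C7–O bond and leaves an aryloxy-dimethylcarbenium ion (13, then 15); the silicon-bearing carbon of the neighbouring vinylsilane attacks this ion (CMe2–CH bond) and the benzylic β-silyl cation loses Me3Si+, which places the double bond between the two former vinyl carbons and regenerates TMSOTf. The closest known reaction types are the Hock rearrangement of cumyl hydroperoxides with interception of the aryloxycarbenium ion by carbon nucleophiles and the vinylsilane-terminated oxocarbenium (Prins) cyclization; their combination in one ring closure on a silyl peroxide is new. Each pyran ring closes by a 6-endo-trig cation–olefin cyclization in which both alkene carbons become ring members. No stereocentre is formed, and the four cyclobutane centres, which see neither base nor a leaving group, stay as set in step 2. The step needs aryl instead of methyl migration, secured by the higher migratory aptitude of the para-alkyl-substituted arene, and attack at the silicon-bearing carbon, secured by the β-silicon effect together with benzylic stabilisation of the cation. Because the chain is carried by Me3Si+ and not by protons, collapse to phenol and acetone and protodesilylation should be held back.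

Compound list
1 | daphnetin (7,8-dihydroxycoumarin) | O=C1C=Cc2ccc(O)c(O)c2O1 | starting material
2 | 8-hydroxy-7-(trifluoromethanesulfonyloxy)coumarin (not isolated) | O=C1C=Cc2ccc(OS(=O)(=O)C(F)(F)F)c(O)c2O1 | intermediate
3 | 7,8-bis(trifluoromethanesulfonyloxy)coumarin | O=C1C=Cc2ccc(OS(=O)(=O)C(F)(F)F)c(OS(=O)(=O)C(F)(F)F)c2O1 | intermediate
4 | (3S,4R,3'S,4'R)-7,7',8,8'-tetrakis(trifluoromethanesulfonyloxy) syn head-to-tail coumarin cyclobutane dimer (bonds C3–C4' and C4–C3', both lactones cis-fused, four ring hydrogens cis) | FC(F)(F)S(=O)(=O)Oc2c(ccc3c2OC(=O)[C@H]2[C@@H]3[C@H]3C(=O)Oc4c(OS(=O)(=O)C(F)(F)F)c(ccc4[C@H]32)OS(=O)(=O)C(F)(F)F)OS(=O)(=O)C(F)(F)F | intermediate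
5 | tributyl(isopropenyl)stannane | CCCC[Sn](CCCC)(CCCC)C(C)=C | starting material
6 | dimer as 4 with isopropenyl in place of the C7 triflate of one half, cyclobutane configuration as in 4 (not isolated) | FC(F)(F)S(=O)(=O)Oc2c(ccc3c2OC(=O)[C@H]2[C@@H]3[C@H]3C(=O)Oc4c(OS(=O)(=O)C(F)(F)F)c(ccc4[C@H]32)OS(=O)(=O)C(F)(F)F)C(C)=C | intermediate
7 | (3S,4R,3'S,4'R)-7,7'-diisopropenyl-8,8'-bis(trifluoromethanesulfonyloxy) syn head-to-tail dimer | FC(F)(F)S(=O)(=O)Oc2c(ccc3c2OC(=O)[C@H]2[C@@H]3[C@H]3C(=O)Oc4c(OS(=O)(=O)C(F)(F)F)c(ccc4[C@H]32)C(C)=C)C(C)=C | intermediate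
8 | (E)-tributyl[2-(trimethylsilyl)ethenyl]stannane | CCCC[Sn](CCCC)(CCCC)/C=C/[Si](C)(C)C | starting material
9 | dimer as 7 with (E)-2-(trimethylsilyl)ethenyl in place of the C8 triflate of one half, cyclobutane configuration as in 4 (not isolated) | C[Si](C)(C)/C=C/c2c(ccc3c2OC(=O)[C@H]2[C@@H]3[C@H]3C(=O)Oc4c(OS(=O)(=O)C(F)(F)F)c(ccc4[C@H]32)C(C)=C)C(C)=C | intermediate
10 | (3S,4R,3'S,4'R)-7,7'-diisopropenyl-8,8'-bis[(E)-2-(trimethylsilyl)ethenyl] syn head-to-tail dimer | C[Si](C)(C)/C=C/c2c(ccc3c2OC(=O)[C@H]2[C@@H]3[C@H]3C(=O)Oc4c(/C=C/[Si](C)(C)C)c(ccc4[C@H]32)C(C)=C)C(C)=C | intermediate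
11 | dimer as 10 with 2-(triethylsilylperoxy)propan-2-yl in place of one isopropenyl group, cyclobutane configuration as in 4 (not isolated) | C[Si](C)(C)/C=C/c2c(ccc3c2OC(=O)[C@H]2[C@@H]3[C@H]3C(=O)Oc4c(/C=C/[Si](C)(C)C)c(ccc4[C@H]32)C(C)=C)C(C)(C)OO[Si](CC)(CC)CC | intermediate
12 | (3S,4R,3'S,4'R)-7,7'-bis[2-(triethylsilylperoxy)propan-2-yl]-8,8'-bis[(E)-2-(trimethylsilyl)ethenyl] syn head-to-tail dimer | C[Si](C)(C)/C=C/c2c(ccc3c2OC(=O)[C@H]2[C@@H]3[C@H]3C(=O)Oc4c(/C=C/[Si](C)(C)C)c(ccc4[C@H]32)C(C)(C)OO[Si](CC)(CC)CC)C(C)(C)OO[Si](CC)(CC)CC | intermediate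
13 | aryloxy-dimethylcarbenium triflate formed by the Hock shift in the first half of 12 (C7–O=CMe2 cation, other half unchanged, cyclobutane configuration as in 4; not isolated) | C[Si](C)(C)/C=C/c2c(ccc3c2OC(=O)[C@H]2[C@@H]3[C@H]3C(=O)Oc4c(/C=C/[Si](C)(C)C)c(ccc4[C@H]32)C(C)(C)OO[Si](CC)(CC)CC)[O+]=C(C)C.[O-]S(=O)(=O)C(F)(F)F | intermediate
14 | half-annulated compound: one 2,2-dimethyl-2H-pyran ring closed, other half still silyl peroxide and vinylsilane, cyclobutane configuration as in 4 (not isolated) | CC1(C)C=Cc2c(ccc3c2OC(=O)[C@H]2[C@@H]3[C@H]3C(=O)Oc4c(/C=C/[Si](C)(C)C)c(ccc4[C@H]32)C(C)(C)OO[Si](CC)(CC)CC)O1 | intermediate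
15 | aryloxy-dimethylcarbenium triflate formed by the Hock shift in the second half of 14, cyclobutane configuration as in 4 (not isolated) | CC1(C)C=Cc2c(ccc3c2OC(=O)[C@H]2[C@@H]3[C@H]3C(=O)Oc4c(/C=C/[Si](C)(C)C)c(ccc4[C@H]32)[O+]=C(C)C)O1.[O-]S(=O)(=O)C(F)(F)F | intermediate
16 | CNP0167575.1, (3S,4R,3'S,4'R) syn head-to-tail cyclobutane dimer of seselin | CC1(C)C=Cc2c(ccc3c2OC(=O)[C@H]2[C@@H]3[C@H]3C(=O)Oc4c5c(ccc4[C@H]32)OC(C)(C)C=C5)O1 | target

Total step count: 6. Longest linear sequence: 6 steps (from 1).

Steps most likely to fail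

Step 2: insufficient enantiofacial discrimination by the Lewis acid, or dimerization through uncomplexed 3, would lower the optical purity. The fallback uses known chemistry, sets out from 3 and comes back at 4. Irradiation of 3 at 366 nm with BF3·OEt2 in CH2Cl2 should give the racemic syn head-to-tail dimer, that is 4 together with its (3R,4S,3'R,4'S) enantiomer F1. Preparative chromatography on an amylose tris(3,5-dimethylphenylcarbamate) phase should separate the two. Compound 4 goes on to step 3, and the enantiomer is split back to 3 by irradiation at 254 nm and recycled.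

Step 6: capture of the aryloxycarbenium ion by adventitious water (collapse to phenol and acetone), methyl migration, or protodesilylation of the vinylsilane before ring closure. The fallback uses known chemistry, sets out from 12 and comes back at 16. Aqueous CF3CO2H in CH2Cl2 deliberately runs the classical Hock cleavage to the phenols with loss of acetone and protodesilylates the vinylsilanes, which should give the 7,7'-dihydroxy-8,8'-divinyl dimer F2. O-Allylation catalysed by Pd(PPh3)4 with tert-butyl 2-methylbut-3-en-2-yl carbonate should give the 7,7'-bis(1,1-dimethylallyl) ether F3. Ring-closing metathesis with the second-generation Grubbs catalyst (CH2Cl2, 40 °C) then closes both pyran rings with loss of ethylene and gives 16.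

Step 5: hydrogen atom transfer to the silylvinyl groups in competition with the isopropenyl groups. The fallback reverses the order of events, sets out from 7 and comes back at 12. The Mukaiyama–Isayama reaction is run on 7, where the isopropenyl groups are the only alkenes, and should give the 7,7'-bis[2-(triethylsilylperoxy)propan-2-yl] 8,8'-bis(triflate) dimer F4. The C8 triflates are then coupled with 8 under phosphine-free Stille conditions (Pd2(dba)3, AsPh3, LiCl, NMP, 60 °C) that a tertiary silyl peroxide should survive.

Further compounds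
F1 | step 2 | (3R,4S,3'R,4'S) enantiomer of dimer tetra-triflate 4 | FC(F)(F)S(=O)(=O)Oc2c(ccc3c2OC(=O)[C@@H]2[C@H]3[C@@H]3C(=O)Oc4c(OS(=O)(=O)C(F)(F)F)c(ccc4[C@@H]32)OS(=O)(=O)C(F)(F)F)OS(=O)(=O)C(F)(F)F
F2 | step 6 | (3S,4R,3'S,4'R)-7,7'-dihydroxy-8,8'-divinyl syn head-to-tail dimer | C=Cc2c(ccc3c2OC(=O)[C@H]2[C@@H]3[C@H]3C(=O)Oc4c(C=C)c(ccc4[C@H]32)O)O
F3 | step 6 | (3S,4R,3'S,4'R)-7,7'-bis(2-methylbut-3-en-2-yloxy)-8,8'-divinyl syn head-to-tail dimer | C=Cc2c(ccc3c2OC(=O)[C@H]2[C@@H]3[C@H]3C(=O)Oc4c(C=C)c(ccc4[C@H]32)OC(C)(C)C=C)OC(C)(C)C=C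
F4 | step 5 | (3S,4R,3'S,4'R)-7,7'-bis[2-(triethylsilylperoxy)propan-2-yl]-8,8'-bis(trifluoromethanesulfonyloxy) syn head-to-tail dimer | FC(F)(F)S(=O)(=O)Oc2c(ccc3c2OC(=O)[C@H]2[C@@H]3[C@H]3C(=O)Oc4c(OS(=O)(=O)C(F)(F)F)c(ccc4[C@H]32)C(C)(C)OO[Si](CC)(CC)CC)C(C)(C)OO[Si](CC)(CC)CC
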